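## Analysis of the target

The target is (3S,3′S,all‑E)‑4′,5′‑didehydro‑4,5′‑retro‑β,β‑carotene‑3,3′‑diol (eschscholtzxanthin, C40H54O2), a C2‑symmetric retro‑carotenoid (carotenoid numbering is used throughout). Two 2,6,6‑trimethylcyclohex‑2‑ene rings (C1–C6 and C1′–C6′) are joined through exocyclic double bonds C6=C7 and C6′=C7′ to a C18 chain. Twelve double bonds are conjugated (C4=C5, C6=C7, C8=C9, C10=C11, C12=C13, C14=C15 and the primed set) and C15–C15′ is a single bond. Every chain double bond therefore lies one position away from where it lies in the normal carotenoid series. The only stereocentres are the carbinol carbons C3 and C3′ (both S), at opposite ends of the chromophore and far too distant for any relay. Ten double bonds are stereogenic and all are E; at C6=C7 this means that C8 is syn to C1 and H7 faces the C5 methyl group. The C3–O bonds are allylic to the whole dodecaene, so acid ionises them (racemisation, dehydration), and the polyene is sensitive to light, oxygen and electrophiles. The synthesis is hard for two reasons. Ring carbon C6 is flanked by quaternary C1 and methyl‑bearing C5, which blocks a direct carbonyl olefination there. The shifted bond pattern means that the usual carotenoid building blocks do not map onto the chain.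

Remarks on the chemistry: the SMILES is read as 3S,3′S with all ten stereogenic double bonds E (6E,6′E included). C20 dialdehyde 4 and dione 1 are taken as purchasable. All polyene operations are assumed to run under argon in dim light.

## Retrosynthetic reasoning

**10 ⇒ 9.** The two C3–O bonds are carried as silyl ethers. Their cleavage by a fluoride source is the only non‑acidic way to free an alcohol that is allylic to twelve conjugated double bonds, so it is placed last.

**9 ⇒ 8 (key disconnection).** No σ bond of the skeleton is cut. The retro pattern of 9 is the normal pattern shifted by one bond, so 9 is the two‑electron reduction product of the 6,6′‑diol 8 with loss of both oxygens. The forward step must form C6=C7 and C6′=C7′ and move all nine chain double bonds of 8 by one position. Three things are gained: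
- The chain of 8 has the normal carotenoid pattern, so it can come from the purchasable dialdehyde 4.
- C6 becomes a carbinol carbon, made by addition to a ketone instead of by an impossible olefination.
- The C6/C6′ configurations and every double‑bond geometry of 8 are erased in the step, so nothing before it needs stereocontrol except C3.

**8 ⇒ 7.** The C7=C8 and C7′=C8′ alkenes of 8 are traced back to alkynes. The neighbouring tertiary hydroxyl groups direct a trans‑selective hydride reduction, and the geometry obtained is immaterial for the key step.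

**7 ⇒ 6 + two molecules of 3.** The bonds C6–C7 and C6′–C7′ are cut, the most hindered bonds of the target and both at fully substituted ring carbons. An acetylide is the smallest carbon nucleophile available, and ketone 3 has no α‑hydrogen, so 1,2‑addition is the only productive path. The union is two‑directional (C22 + 2 × C9) and uses the symmetry of the target.

**6 ⇒ 5 ⇒ 4.** The terminal alkyne carbons C7 and C7′ are the only carbons the C20 dialdehyde 4 lacks. A two‑fold aldehyde‑to‑alkyne homologation through the bis(dibromoalkene) 5 supplies them and delivers the bis‑acetylide 6 directly.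

**3 ⇒ 2 ⇒ 1.** Ketone 3 is the silyl ether of hydroxy‑enone 2. Its carbonyl carbon is C6 of the target and its carbinol carbon is C3. Compound 2 comes from the achiral dione 1 by enantioselective reduction of the less hindered carbonyl group. This single catalytic event, used on both halves, sets both stereocentres of the target.

## Alternatives that were turned down

**Alternative 1:** the textbook route, a double Wittig olefination forming C10=C11 and C10′=C11′ from the retro C14 phosphonium salt A1 and the C12 dialdehyde A2, giving 9.
- Neither partner is a stock building block, because the retro pattern shifts every double bond. A2 is the 3,8‑dimethyl isomer of the usual central dialdehyde and needs its own synthesis.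
- A1 requires the exocyclic C6=C7 bond to be built on the ring first, and its salt formation is acidic, which is the condition that ionises C3–O.
- The ylide of A1 is a trienyl ylide with charge also at C8 and C6, so regiochemical leakage is expected.
- Both new double bonds form as E/Z mixtures, and the C6=C7 geometry must be set early and carried.
- The route is long and linear and has no stereoconvergence.

**Alternative 2:** disconnection of C15–C15′. Pinacol homocoupling of the C20 aldehyde A3 gives the 15,15′‑diol A4, followed by an acid‑induced double 1,12‑dehydration (ionisation at C15, proton loss at C4, as in the formation of anhydro‑vitamin A).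
- The cation at C15 sits next to the second carbinol carbon, so a 1,2‑hydride shift to a conjugated ketone is intramolecular and should beat a deprotonation eleven atoms away.
- The proton can also be lost from the C5 methyl group.
- Under the same acid the C3–O bond of the product ionises more easily than the carbinols of A4.
- A3 itself needs a multi‑step all‑E synthesis.

**Alternative 3:** disconnection of C13–C14 and C13′–C14′. A double Stille coupling of two molecules of the retro C18 iodide A5 with the bis‑stannyl diene A6 would give 9.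
- The key step would make two unhindered sp2–sp2 single bonds and set nothing.
- The real problems (the hindered exocyclic C6=C7 bond and each double‑bond geometry) are moved into a long linear synthesis of the light‑ and acid‑sensitive iodo‑pentaene A5.
- Stoichiometric tin is needed at the last carbon–carbon bond formation.

Key step: step 6

## Route

Step 1
Reactants: 1 ketoisophorone (2,6,6‑trimethylcyclohex‑2‑ene‑1,4‑dione)
Product: 2 (S)‑phorenol, (4S)‑4‑hydroxy‑2,6,6‑trimethylcyclohex‑2‑en‑1‑one
Conditions: RuCl[(S,S)‑TsDPEN](p‑cymene) (0.5 mol %), KOH (1 mol %), i‑PrOH, 20 °C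
Reagents that add atoms: none
Why: Noyori–Ikariya asymmetric transfer hydrogenation; only the C4 carbonyl is accessible, since C1 is flanked by the quaternary carbon and the methyl‑bearing alkene carbon. With the enone π‑system in the role of the aryl group of an aryl alkyl ketone, the (S,S) ligand should give the 4S alcohol (the mirror‑image complex is used if the sense proves opposite).

Step 2
Reactants: 2 (S)‑phorenol
Product: 3 (4S)‑4‑(tert‑butyldimethylsilyloxy)‑2,6,6‑trimethylcyclohex‑2‑en‑1‑one
Conditions: TBSCl, imidazole, DMF, 20 °C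
Reagents that add atoms: tert‑butyldimethylsilyl chloride, CC(C)(C)[Si](C)(C)Cl
Why: Standard silylation of a secondary alcohol; the silyl ether cannot become a metal alkoxide in steps 4–6 and is removed at the end without acid. The stereocentre is not touched.

Step 3
Reactants: 4 crocetin dialdehyde, (2E,4E,6E,8E,10E,12E,14E)‑2,6,11,15‑tetramethylhexadeca‑2,4,6,8,10,12,14‑heptaenedial
Product: 5 (3E,5E,7E,9E,11E,13E,15E)‑1,1,18,18‑tetrabromo‑3,7,12,16‑tetramethyloctadeca‑1,3,5,7,9,11,13,15,17‑nonaene
Conditions: CBr4, PPh3, Zn, CH2Cl2, 0 → 20 °C, dark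
Reagents that add atoms: carbon tetrabromide, BrC(Br)(Br)Br
Why: Two‑fold dibromomethylenation (first stage of the Corey–Fuchs reaction) of an α‑methyl enal; zinc keeps the medium free of acid and phosphorus bromides, which protects the polyene.

Step 4
Reactants: 5 tetrabromo‑nonaene; 3 (4S)‑silyloxy‑enone (2.2 equiv)
Product: 7 (3S,3′S,6RS,6′RS)‑3,3′‑bis(tert‑butyldimethylsilyloxy)‑7,8,7′,8′‑tetradehydro‑ε,ε‑carotene‑6,6′‑diol (C40 diyne‑diol with tertiary OH at C6 and C6′, alkynes C7≡C8 and C7′≡C8′ and the all‑E heptaene C9–C9′), via dilithium C22 diacetylide 6 (not isolated)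
Conditions: n‑BuLi (4.1 equiv), THF, −78 °C; then 3, −78 → 0 °C; H2O
Reagents that add atoms: n‑butyllithium, [Li]CCCC (supplies the lithium of 6; none of its atoms other than hydrogen remains in 7)
Why: Second stage of the Corey–Fuchs reaction (Br/Li exchange, Fritsch–Buttenberg–Wiechell shift, deprotonation) gives the bis‑acetylide 6. It adds 1,2 to the hindered carbonyl of 3, which has no α‑hydrogen, as acetylides do with 2,6,6‑trimethylcyclohexenones. The configuration at C6 and C6′ is not controlled and need not be, because both centres are destroyed in step 6.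

Step 5
Reactants: 7 C40 diyne‑diol
Product: 8 (3S,3′S,6RS,6′RS)‑3,3′‑bis(tert‑butyldimethylsilyloxy)‑ε,ε‑carotene‑6,6′‑diol (all‑E nonaene C7–C7′ between the two tertiary, doubly allylic carbinol carbons C6 and C6′)
Conditions: NaAlH2(OCH2CH2OMe)2 (6 equiv), THF, 0 → 20 °C; aq. KNaC4H4O6
Reagents that add atoms: none
Why: Alkoxide‑directed trans‑hydroalumination of the two propargylic alcohols and protonolysis give the E‑allylic alcohols. Alkenes not next to an alkoxide and the silyl ethers are inert to the reagent.

Step 6
Reactants: 8 C40 nonaene‑6,6′‑diol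
Product: 9 (3S,3′S,all‑E)‑3,3′‑bis(tert‑butyldimethylsilyloxy)‑4′,5′‑didehydro‑4,5′‑retro‑β,β‑carotene (bis‑silyl ether of the target)
Conditions: TiCl3 (8 equiv), LiAlH4 (4 equiv), THF, reflux then 0 °C; slow addition of 8 (final 0.005 M), 0 → 20 °C, dark; aq. K2CO3
Reagents that add atoms: none
Why: Vinylogous McMurry‑type deoxygenation (reductive 1,20‑elimination): both tertiary hydroxyls become titanium alkoxides, the doubly allylic C6–O bond breaks by inner‑sphere electron transfer to a radical delocalised from C4 to C8′, and cleavage of the second C–O bond at C6′ gives the closed‑shell retro‑dodecaene as strong Ti–O bonds form. The closest known reaction type is the low‑valent‑titanium reductive elimination of 2‑ene‑1,4‑diols and 2,4‑diene‑1,6‑diols to dienes and trienes (the Kuhn–Winterstein conversion of polyene glycols is the older relative); the present case lengthens the conjugated relay. No ring is closed and no stereocentre is created; the uncontrolled centres C6 and C6′ are destroyed, so all three diastereomers of 8 converge on 9. All ten stereogenic double bonds of 9 are new: those at C8, C10, C12 and C14 (and the primed ones) arise from single bonds that are s‑trans in the planar polyene of 8, while the former double bonds become freely rotating single bonds, so the chain should emerge E whatever the geometrical purity of 8. At C6=C7 the E isomer is expected to be preferred because it puts H7, not C8, in the plane beside the C5 methyl group (allylic 1,3‑strain) and lets C8 lie between the two out‑of‑plane C1 methyl groups; the delocalised radical has a low rotational barrier about C6–C7 and can adopt this arrangement before the second oxygen leaves. The step needs cleavage of C6–O with retention of C3–O: the C3 oxygen is a silyl ether that cannot become a titanium alkoxide, and C3 stays sp3 throughout, so its configuration is untouched. High dilution favours the unimolecular loss of the second oxygen over bimolecular coupling of polyenyl radicals.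

Step 7
Reactants: 9 bis‑silyl ether
Product: 10 (3S,3′S,all‑E)‑4′,5′‑didehydro‑4,5′‑retro‑β,β‑carotene‑3,3′‑diol (eschscholtzxanthin, the target)
Conditions: Bu4NF, AcOH (1:1), THF, 0 → 20 °C, dark; crystallisation
Reagents that add atoms: none
Why: Fluoride‑induced Si–O cleavage at silicon leaves the C3–O bonds intact, so the configuration is retained; buffering with acetic acid avoids both strong base and free acid near the ionisable allylic carbinols.

## Compound list

1 | ketoisophorone (2,6,6‑trimethylcyclohex‑2‑ene‑1,4‑dione) | CC1=CC(=O)CC(C)(C)C1=O | starting material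
2 | (S)‑phorenol, (4S)‑4‑hydroxy‑2,6,6‑trimethylcyclohex‑2‑en‑1‑one | CC1=C[C@@H](O)CC(C)(C)C1=O | intermediate
3 | (4S)‑4‑(tert‑butyldimethylsilyloxy)‑2,6,6‑trimethylcyclohex‑2‑en‑1‑one | CC1=C[C@@H](O[Si](C)(C)C(C)(C)C)CC(C)(C)C1=O | intermediate
4 | crocetin dialdehyde (all‑E C20 heptaenedial) | O=C/C(C)=C/C=C/C(C)=C/C=C/C=C(C)/C=C/C=C(C)/C=O | starting material
5 | (3E,5E,7E,9E,11E,13E,15E)‑1,1,18,18‑tetrabromo‑3,7,12,16‑tetramethyloctadeca‑1,3,5,7,9,11,13,15,17‑nonaene | BrC(Br)=C/C(C)=C/C=C/C(C)=C/C=C/C=C(C)/C=C/C=C(C)/C=C(Br)Br | intermediate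
6 | dilithium (3E,5E,7E,9E,11E,13E,15E)‑3,7,12,16‑tetramethyloctadeca‑3,5,7,9,11,13,15‑heptaene‑1,17‑diyne‑1,18‑diide | [Li]C#C/C(C)=C/C=C/C(C)=C/C=C/C=C(C)/C=C/C=C(C)/C#C[Li] | intermediate (not isolated)
7 | (3S,3′S,6RS,6′RS)‑3,3′‑bis(tert‑butyldimethylsilyloxy)‑7,8,7′,8′‑tetradehydro‑ε,ε‑carotene‑6,6′‑diol | CC1=C[C@@H](O[Si](C)(C)C(C)(C)C)CC(C)(C)C1(O)C#C/C(C)=C/C=C/C(C)=C/C=C/C=C(C)/C=C/C=C(C)/C#CC1(O)C(C)=C[C@@H](O[Si](C)(C)C(C)(C)C)CC1(C)C | intermediate
8 | (3S,3′S,6RS,6′RS,all‑E)‑3,3′‑bis(tert‑butyldimethylsilyloxy)‑ε,ε‑carotene‑6,6′‑diol | CC1=C[C@@H](O[Si](C)(C)C(C)(C)C)CC(C)(C)C1(O)/C=C/C(C)=C/C=C/C(C)=C/C=C/C=C(C)/C=C/C=C(C)/C=C/C1(O)C(C)=C[C@@H](O[Si](C)(C)C(C)(C)C)CC1(C)C | intermediate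
9 | (3S,3′S,all‑E)‑3,3′‑bis(tert‑butyldimethylsilyloxy)‑4′,5′‑didehydro‑4,5′‑retro‑β,β‑carotene | CC1=C[C@@H](O[Si](C)(C)C(C)(C)C)CC(C)(C)\C1=C/C=C(C)/C=C/C=C(C)/C=C/C=C/C(C)=C/C=C/C(C)=C/C=C1/C(C)=C[C@@H](O[Si](C)(C)C(C)(C)C)CC1(C)C | intermediate
10 | (3S,3′S,all‑E)‑4′,5′‑didehydro‑4,5′‑retro‑β,β‑carotene‑3,3′‑diol (eschscholtzxanthin) | CC1=C[C@@H](O)CC(C)(C)\C1=C/C=C(C)/C=C/C=C(C)/C=C/C=C/C(C)=C/C=C/C(C)=C/C=C1/C(C)=C[C@@H](O)CC1(C)C | target

## Step count and risk

Total steps: 7. Longest linear sequence: 6 (steps 1, 2, 4, 5, 6, 7 from compound 1; the branch from compound 4 is steps 3–7).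

**Step 6 (key step).**
- What may go wrong: expulsion of the C3 silyloxy group when spin or charge density builds up at C4 (an elimination inside the ring); bimolecular coupling of the polyenyl radical before the distant second oxygen is lost; incomplete preference for the 6E geometry; Lewis‑acid ionisation of the new allylic C3–O bonds.
- Why: the two reacting centres are twenty atoms apart, and the product is more sensitive than the substrate.
- Fallback: this leaves the metal‑alkoxide homolysis for an ionic substitution and 1,20‑dehalogenation sequence, the Kuhn–Winterstein reaction. It sets out from 8. Treatment with P2I4 and pyridine in CH2Cl2 at 0 °C should replace both tertiary hydroxyl groups by iodide to give the bis‑allylic diiodide F1 (or its allylic isomers, not isolated). This extrudes iodine across the conjugated system and returns to the route at 9. The iodine set free is the usual catalyst for equilibrating polyene geometry, so this variant also addresses a 6Z content before aqueous Na2S2O3 work‑up.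

**Step 4.**
- What may go wrong: incomplete second addition and aggregation or precipitation of the dilithium species 6, and vinylogous deprotonation of 3 at its carbinol carbon.
- Why: a poorly soluble, doubly charged polyene nucleophile has to attack a hindered carbonyl twice.
- Fallback: the union is moved from C6–C7 to the C11=C12 double bonds, so that the hindered ketone meets a small, soluble acetylide. It sets out from 3. Addition of the dilithium derivative of commercial (E)‑3‑methylpent‑2‑en‑4‑yn‑1‑ol (n‑BuLi, THF, −78 °C) should give the C15 yne‑diol F2. Selective Appel bromination of the primary allylic alcohol (CBr4, PPh3) gives the bromide F3, and Michaelis–Arbuzov reaction with P(OEt)3 gives the phosphonate F4. A two‑fold Horner–Wadsworth–Emmons reaction of F4 (NaN(SiMe3)2, THF) with commercial (2E,4E,6E)‑2,7‑dimethylocta‑2,4,6‑trienedial then returns to the route at 7. E/Z mixtures at C11=C12 are tolerable because step 6 erases them.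

**Step 5.**
- What may go wrong: hydride delivery beyond the propargylic positions into the conjugated system, or aluminate‑induced loss of the tertiary oxygen at elevated temperature.
- Why: the alkynes are conjugated with a heptaene, and the alkoxides are doubly activated.
- Fallback: this uses the stereoconvergence of the key step instead of a trans‑selective hydride. It sets out from 7. Boland semi‑reduction (zinc dust activated with Cu(OAc)2 and AgNO3, MeOH/H2O, 20 °C) is chemoselective for conjugated triple bonds and should give the (7Z,7′Z)‑diol F5. Under the conditions of step 6, F5 returns to the route at 9, because the C7=C8 and C7′=C8′ bonds become single bonds there.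

**Step 1.**
- What may go wrong: conjugate reduction of the ene‑dione, reduction at the wrong carbonyl, and erosion of enantiomeric purity by the reversibility of hydrogen transfer to an allylic alcohol.
- Why: the substrate is an activated ene‑dione, not a simple aryl ketone.
- Fallback: a resolution replaces the catalytic asymmetric step. It sets out from 1. Luche reduction (NaBH4, CeCl3·7H2O, MeOH, −20 °C) should reduce the accessible carbonyl to racemic phorenol F6. Steglich esterification with (S)‑2‑methoxy‑2‑phenylacetic acid (DCC, DMAP) gives the diastereomeric esters F7 (4S) and F8 (4R), which are separated by chromatography or crystallisation. Methanolysis of F7 (K2CO3, MeOH) returns to the route at 2. F8 can be recycled by methanolysis and oxidation back to 1.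

## Further compounds

F1 | step 6 | (3S,3′S)‑3,3′‑bis(tert‑butyldimethylsilyloxy)‑6,6′‑diiodo‑ε,ε‑carotene | CC1=C[C@@H](O[Si](C)(C)C(C)(C)C)CC(C)(C)C1(I)/C=C/C(C)=C/C=C/C(C)=C/C=C/C=C(C)/C=C/C=C(C)/C=C/C1(I)C(C)=C[C@@H](O[Si](C)(C)C(C)(C)C)CC1(C)C
F2 | step 4 | (2E)‑5‑[(4S)‑4‑(tert‑butyldimethylsilyloxy)‑1‑hydroxy‑2,6,6‑trimethylcyclohex‑2‑en‑1‑yl]‑3‑methylpent‑2‑en‑4‑yn‑1‑ol | CC1=C[C@@H](O[Si](C)(C)C(C)(C)C)CC(C)(C)C1(O)C#C/C(C)=C/CO
F3 | step 4 | (4S)‑1‑[(3E)‑5‑bromo‑3‑methylpent‑3‑en‑1‑ynyl]‑4‑(tert‑butyldimethylsilyloxy)‑2,6,6‑trimethylcyclohex‑2‑en‑1‑ol | CC1=C[C@@H](O[Si](C)(C)C(C)(C)C)CC(C)(C)C1(O)C#C/C(C)=C/CBr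
F4 | step 4 | diethyl [(2E)‑5‑[(4S)‑4‑(tert‑butyldimethylsilyloxy)‑1‑hydroxy‑2,6,6‑trimethylcyclohex‑2‑en‑1‑yl]‑3‑methylpent‑2‑en‑4‑ynyl]phosphonate | CC1=C[C@@H](O[Si](C)(C)C(C)(C)C)CC(C)(C)C1(O)C#C/C(C)=C/CP(=O)(OCC)OCC
F5 | step 5 | (3S,3′S,6RS,6′RS,7Z,7′Z)‑3,3′‑bis(tert‑butyldimethylsilyloxy)‑ε,ε‑carotene‑6,6′‑diol | CC1=C[C@@H](O[Si](C)(C)C(C)(C)C)CC(C)(C)C1(O)/C=C\C(C)=C\C=C\C(C)=C\C=C\C=C(C)\C=C\C=C(C)\C=C/C1(O)C(C)=C[C@@H](O[Si](C)(C)C(C)(C)C)CC1(C)C
F6 | step 1 | racemic phorenol, 4‑hydroxy‑2,6,6‑trimethylcyclohex‑2‑en‑1‑one | CC1=CC(O)CC(C)(C)C1=O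
F7 | step 1 | (1S)‑3,5,5‑trimethyl‑4‑oxocyclohex‑2‑en‑1‑yl (2S)‑2‑methoxy‑2‑phenylacetate | CC1=C[C@@H](OC(=O)[C@@H](OC)c2ccccc2)CC(C)(C)C1=O
F8 | step 1 | (1R)‑3,5,5‑trimethyl‑4‑oxocyclohex‑2‑en‑1‑yl (2S)‑2‑methoxy‑2‑phenylacetate | CC1=C[C@H](OC(=O)[C@@H](OC)c2ccccc2)CC(C)(C)C1=O
A1 | alternative 1 | [(2E,4E)‑4‑[(4S)‑4‑(tert‑butyldimethylsilyloxy)‑2,6,6‑trimethylcyclohex‑2‑en‑1‑ylidene]‑2‑methylbut‑2‑enyl]triphenylphosphonium bromide | CC1=C[C@@H](O[Si](C)(C)C(C)(C)C)CC(C)(C)\C1=C/C=C(C)/C[P+](c2ccccc2)(c2ccccc2)c2ccccc2.[Br-]
A2 | alternative 1 | (2E,4E,6E,8E)‑3,8‑dimethyldeca‑2,4,6,8‑tetraenedial | O=C/C=C(C)/C=C/C=C/C(C)=C/C=O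
A3 | alternative 2 | (3R,all‑E)‑3‑(tert‑butyldimethylsilyloxy)retinal | CC1=C(/C=C/C(C)=C/C=C/C(C)=C/C=O)C(C)(C)C[C@H](O[Si](C)(C)C(C)(C)C)C1
A4 | alternative 2 | (3R,3′R)‑3,3′‑bis(tert‑butyldimethylsilyloxy)‑15,15′‑dihydro‑β,β‑carotene‑15,15′‑diol | CC1=C(/C=C/C(C)=C/C=C/C(C)=C/C(O)C(O)/C=C(C)/C=C/C=C(C)/C=C/C2=C(C)C[C@@H](O[Si](C)(C)C(C)(C)C)CC2(C)C)C(C)(C)C[C@H](O[Si](C)(C)C(C)(C)C)C1
A5 | alternative 3 | (4S)‑4‑(tert‑butyldimethylsilyloxy)‑1‑[(2E,4E,6E)‑7‑iodo‑3‑methylocta‑2,4,6‑trienylidene]‑2,6,6‑trimethylcyclohex‑2‑ene (6E) | CC1=C[C@@H](O[Si](C)(C)C(C)(C)C)CC(C)(C)\C1=C/C=C(C)/C=C/C=C(C)/I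
A6 | alternative 3 | (1E,3E)‑1,4‑bis(tributylstannyl)buta‑1,3‑diene | CCCC[Sn](CCCC)(CCCC)/C=C/C=C/[Sn](CCCC)(CCCC)CCCC
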